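**Retrosynthetic overview**
1. Ring B, the 2,2-dimethyl-2H-pyran (O1–C2–C3=C4–C4a–C8a), is made last by forming C4–C4a in a gold-catalysed 6-endo-dig hydroarylation of an aryl 1,1-dimethylpropargyl ether. The plan rests on C4a lying para to the C7 methoxy group, which makes it the most nucleophilic free carbon ortho to the ether oxygen.
2. The cyclisation substrate already carries the (S)-benzylic (Z)-enol ether side chain with both hydroxyl groups silylated; fluoride then releases the target.
3. The (Z)-enol ether comes from aluminium amide isomerisation of an oxiranyl ether, made by epoxidation of a 2-arylallyl ether, itself from Williamson union of an (S)-1-arylethanol with a 2-arylallyl bromide.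
4. The (S)-alcohol comes from CBS reduction of 4-O-(1,1-dimethylpropargyl)-2-O-methyl-2,4-dihydroxyacetophenone; the allyl bromide from copper-catalysed carbomagnesiation of propargyl alcohol by the Grignard reagent of silylated 2-bromo-5-methylphenol.
5. Ring order: benzene rings A (chromene) and C (cresol) are bought; ring B is the only ring formed.

Key step: step 11

Remark: the cresol oxygen is carried as a triisopropylsilyl ether and the primary alcohol as a tert-butyldimethylsilyl ether, because the aryl silyl ether must survive a Grignard reagent, a sodium alkoxide and an aluminium amide; both are removed by fluoride at the end.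
Remark: oxirane 17 is used as the mixture of its two epimers at the oxirane carbon, since that carbon becomes sp2 in step 9.

**Route**

Step 1
Reactants: 1 2,4-dihydroxyacetophenone; 2 3-chloro-3-methylbut-1-yne
Product: 3 1-[2-hydroxy-4-(2-methylbut-3-yn-2-yloxy)phenyl]ethanone
Conditions: K2CO3, KI (cat.), CuI (cat.), acetone, 56 °C
Reagents that add atoms: none
Why: The 2-OH is held in a hydrogen bond to the acetyl group, so only the more acidic 4-phenoxide should be alkylated by the tertiary propargylic chloride in a copper-assisted propargylic etherification of the Williamson type.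

Step 2
Reactants: 3 1-[2-hydroxy-4-(2-methylbut-3-yn-2-yloxy)phenyl]ethanone
Product: 4 1-[2-methoxy-4-(2-methylbut-3-yn-2-yloxy)phenyl]ethanone
Conditions: MeI, K2CO3, DMF, 40 °C
Reagents that add atoms: iodomethane, CI
Why: Williamson O-methylation of the remaining phenol in a dipolar aprotic solvent, with a carbonate base too weak to touch the alkyne C–H.

Step 3
Reactants: 4 1-[2-methoxy-4-(2-methylbut-3-yn-2-yloxy)phenyl]ethanone
Product: 6 (S)-1-[2-methoxy-4-(2-methylbut-3-yn-2-yloxy)phenyl]ethanol, via catechol borate ester 5 (not isolated)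
Conditions: (R)-1-methyl-3,3-diphenyltetrahydro-1H,3H-pyrrolo[1,2-c][1,3,2]oxazaborole (10 mol %), catecholborane, toluene, −40 °C; then H2O, wash with aq NaOH
Reagents that add atoms: none
Why: Corey–Bakshi–Shibata reduction, in which the (R)-oxazaborolidine should bind the ketone with the aryl group as the large substituent and deliver hydride to the Re face to set the (S) centre, while catecholborane at low temperature does not hydroborate the alkyne.

Step 4
Reactants: 7 2-bromo-5-methylphenol
Product: 8 (2-bromo-5-methylphenoxy)triisopropylsilane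
Conditions: TIPSCl, imidazole, DMF, 40 °C
Reagents that add atoms: chlorotriisopropylsilane, CC(C)[Si](Cl)(C(C)C)C(C)C
Why: Imidazole-promoted O-silylation of a phenol, with the bulky silyl group chosen to resist silyl migration and alkoxide attack later.

Step 5
Reactants: 8 (2-bromo-5-methylphenoxy)triisopropylsilane; 9 propargyl alcohol (prop-2-yn-1-ol)
Product: 13 2-[4-methyl-2-(triisopropylsilyloxy)phenyl]prop-2-en-1-ol, via arylmagnesium bromide 10 (not isolated), via chloromagnesium prop-2-yn-1-olate 11 (not isolated), via oxamagnesacycle 12 (not isolated)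
Conditions: 8, Mg, THF, 60 °C; separately 9, i-PrMgCl (1.0 equiv), THF, 0 °C; combine, CuI (10 mol %), 0 → 40 °C; then H2O
Reagents that add atoms: none
Why: Copper-catalysed anti-carbomagnesiation of a propargylic magnesium alkoxide should place the aryl group on C2 and magnesium on C3 inside a five-membered chelate, so protonolysis gives the 2-arylallyl alcohol.

Step 6
Reactants: 13 2-[4-methyl-2-(triisopropylsilyloxy)phenyl]prop-2-en-1-ol
Product: 14 [2-(3-bromoprop-1-en-2-yl)-5-methylphenoxy]triisopropylsilane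
Conditions: CBr4, PPh3, CH2Cl2, 0 °C; used promptly
Reagents that add atoms: tetrabromomethane, BrC(Br)(Br)Br
Why: The Appel reaction converts the primary allylic alcohol into the bromide under neutral conditions that spare the aryl silyl ether.

Step 7
Reactants: 6 (S)-1-[2-methoxy-4-(2-methylbut-3-yn-2-yloxy)phenyl]ethanol; 14 [2-(3-bromoprop-1-en-2-yl)-5-methylphenoxy]triisopropylsilane
Product: 16 {2-[3-{(1S)-1-[2-methoxy-4-(2-methylbut-3-yn-2-yloxy)phenyl]ethoxy}prop-1-en-2-yl]-5-methylphenoxy}triisopropylsilane, via sodium alkoxide 15 (not isolated)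
Conditions: 6, NaH (1.05 equiv), THF, 0 °C; then 14, Bu4NI (cat.), 0 °C → rt
Reagents that add atoms: none
Why: Williamson ether synthesis on a reactive 2-substituted allylic bromide, whose direct and allylic displacement pathways give the same ether, and the C–O bond at the stereocentre is never broken, so the (S) configuration is retained.

Step 8
Reactants: 16 {2-[3-{(1S)-1-[2-methoxy-4-(2-methylbut-3-yn-2-yloxy)phenyl]ethoxy}prop-1-en-2-yl]-5-methylphenoxy}triisopropylsilane
Product: 17 {2-[2-({(1S)-1-[2-methoxy-4-(2-methylbut-3-yn-2-yloxy)phenyl]ethoxy}methyl)oxiran-2-yl]-5-methylphenoxy}triisopropylsilane (both epimers at the oxirane carbon)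
Conditions: dimethyldioxirane (acetone solution, 1.2 equiv), CH2Cl2–acetone, −20 → 0 °C; evaporate and use crude
Reagents that add atoms: dimethyldioxirane, CC1(C)OO1
Why: Neutral electrophilic epoxidation of the only alkene present, since the terminal alkyne and the alkoxyarenes react far more slowly and no acid is formed that could ionise the benzylic ether or the tertiary benzylic oxirane.

Step 9
Reactants: 17 {2-[2-({(1S)-1-[2-methoxy-4-(2-methylbut-3-yn-2-yloxy)phenyl]ethoxy}methyl)oxiran-2-yl]-5-methylphenoxy}triisopropylsilane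
Product: 19 (Z)-3-{(1S)-1-[2-methoxy-4-(2-methylbut-3-yn-2-yloxy)phenyl]ethoxy}-2-[4-methyl-2-(triisopropylsilyloxy)phenyl]prop-2-en-1-ol, via diethylaluminium alkoxide 18 (not isolated)
Conditions: Et2Al(NC9H18) (4 equiv, made from Et2AlCl and lithium 2,2,6,6-tetramethylpiperidide LiNC9H18 at 0 °C), toluene, 0 °C → rt; then H2O at 0 °C
Reagents that add atoms: none
Why: Aluminium amide isomerisation of an epoxide to an allylic alcohol, in which aluminium binds the oxirane oxygen and the amide nitrogen removes a syn proton from the OCH2 group (the only β-carbon bearing hydrogen) through a six-membered transition state where the alkoxy group turns away from the nearly eclipsing aryl group and so should end cis to the CH2O arm, giving the (Z)-enol ether with the (S) centre untouched.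

Step 10
Reactants: 19 (Z)-3-{(1S)-1-[2-methoxy-4-(2-methylbut-3-yn-2-yloxy)phenyl]ethoxy}-2-[4-methyl-2-(triisopropylsilyloxy)phenyl]prop-2-en-1-ol
Product: 20 tert-butyl{[(Z)-3-{(1S)-1-[2-methoxy-4-(2-methylbut-3-yn-2-yloxy)phenyl]ethoxy}-2-[4-methyl-2-(triisopropylsilyloxy)phenyl]prop-2-en-1-yl]oxy}dimethylsilane
Conditions: TBSCl, imidazole, CH2Cl2, 0 °C → rt
Reagents that add atoms: tert-butylchlorodimethylsilane, CC(C)(C)[Si](C)(C)Cl
Why: Imidazole-promoted silylation of the primary allylic alcohol under weakly basic conditions that leave the enol ether and benzylic ether intact.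

Step 11
Reactants: 20 tert-butyl{[(Z)-3-{(1S)-1-[2-methoxy-4-(2-methylbut-3-yn-2-yloxy)phenyl]ethoxy}-2-[4-methyl-2-(triisopropylsilyloxy)phenyl]prop-2-en-1-yl]oxy}dimethylsilane
Product: 21 tert-butyl{[(Z)-3-[(1S)-1-(7-methoxy-2,2-dimethyl-2H-chromen-6-yl)ethoxy]-2-[4-methyl-2-(triisopropylsilyloxy)phenyl]prop-2-en-1-yl]oxy}dimethylsilane
Conditions: Ph3PAuNTf2 (3 mol %), 2,6-di-tert-butylpyridine (5 mol %), 4 Å MS, CH2Cl2, rt
Reagents that add atoms: none
Why: The cationic monovalent gold centre of Ph3PAuNTf2 binds the terminal alkyne of 20 and the arene carbon para to the methoxy group attacks it anti in a Friedel–Crafts-type step; rearomatisation of the arenium ion and protodeauration of the vinylgold species then release the C3=C4 alkene and the catalyst. The closest known reaction is the gold-catalysed intramolecular hydroarylation of aryl propargyl ethers, 1,1-dimethylpropargyl ethers included, to 2H-chromenes. Ring B closes in the 6-endo-dig mode, which a terminal alkyne held by a gem-dimethyl group should favour over 5-exo closure. No stereocentre is formed, and the (S) centre and the (Z)-enol ether take no part and should pass unchanged. The step needs regioselectivity for the carbon para to OMe over the carbon flanked by both oxygens, which the para-methoxy activation and the crowding of the flanked position should secure; it also needs chemoselectivity for the alkyne over the benzylic enol ether, which the silyl caps on both hydroxyls, the preformed acid-free catalyst and the hindered pyridine buffer are meant to secure.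

Step 12
Reactants: 21 tert-butyl{[(Z)-3-[(1S)-1-(7-methoxy-2,2-dimethyl-2H-chromen-6-yl)ethoxy]-2-[4-methyl-2-(triisopropylsilyloxy)phenyl]prop-2-en-1-yl]oxy}dimethylsilane
Product: 22 2-{(Z)-3-hydroxy-1-[(1S)-1-(7-methoxy-2,2-dimethyl-2H-chromen-6-yl)ethoxy]prop-1-en-2-yl}-5-methylphenol
Conditions: Bu4NF (2.5 equiv), THF, 0 °C → rt; then H2O
Reagents that add atoms: none
Why: Fluoride-mediated cleavage of both silyl ethers under basic, acid-free conditions, which the acid-labile benzylic enol ether and the chromene should tolerate.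

**Compound list**
1 | 2,4-dihydroxyacetophenone | CC(=O)c1ccc(O)cc1O | starting material
2 | 3-chloro-3-methylbut-1-yne | CC(C)(Cl)C#C | starting material
3 | 1-[2-hydroxy-4-(2-methylbut-3-yn-2-yloxy)phenyl]ethanone | CC(=O)c1ccc(OC(C)(C)C#C)cc1O | intermediate
4 | 1-[2-methoxy-4-(2-methylbut-3-yn-2-yloxy)phenyl]ethanone | CC(=O)c1ccc(OC(C)(C)C#C)cc1OC | intermediate
5 | 2-{(1S)-1-[2-methoxy-4-(2-methylbut-3-yn-2-yloxy)phenyl]ethoxy}-1,3,2-benzodioxaborole (catechol borate ester, formed in the flask) | COc1cc(OC(C)(C)C#C)ccc1[C@H](C)OB1Oc2ccccc2O1 | intermediate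
6 | (S)-1-[2-methoxy-4-(2-methylbut-3-yn-2-yloxy)phenyl]ethanol | COc1cc(OC(C)(C)C#C)ccc1[C@H](C)O | intermediate
7 | 2-bromo-5-methylphenol | Cc1ccc(Br)c(O)c1 | starting material
8 | (2-bromo-5-methylphenoxy)triisopropylsilane | Cc1ccc(Br)c(O[Si](C(C)C)(C(C)C)C(C)C)c1 | intermediate
9 | propargyl alcohol (prop-2-yn-1-ol) | C#CCO | starting material
10 | [4-methyl-2-(triisopropylsilyloxy)phenyl]magnesium bromide (formed in the flask) | Cc1ccc([Mg]Br)c(O[Si](C(C)C)(C(C)C)C(C)C)c1 | intermediate
11 | chloromagnesium prop-2-yn-1-olate (formed in the flask) | C#CCO[Mg]Cl | intermediate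
12 | 4-[4-methyl-2-(triisopropylsilyloxy)phenyl]-2,5-dihydro-1,2-oxamagnesole (formed in the flask) | Cc1ccc(C2=C[Mg]OC2)c(O[Si](C(C)C)(C(C)C)C(C)C)c1 | intermediate
13 | 2-[4-methyl-2-(triisopropylsilyloxy)phenyl]prop-2-en-1-ol | C=C(CO)c1ccc(C)cc1O[Si](C(C)C)(C(C)C)C(C)C | intermediate
14 | [2-(3-bromoprop-1-en-2-yl)-5-methylphenoxy]triisopropylsilane | C=C(CBr)c1ccc(C)cc1O[Si](C(C)C)(C(C)C)C(C)C | intermediate
15 | sodium (S)-1-[2-methoxy-4-(2-methylbut-3-yn-2-yloxy)phenyl]ethanolate (formed in the flask) | COc1cc(OC(C)(C)C#C)ccc1[C@H](C)[O-].[Na+] | intermediate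
16 | {2-[3-{(1S)-1-[2-methoxy-4-(2-methylbut-3-yn-2-yloxy)phenyl]ethoxy}prop-1-en-2-yl]-5-methylphenoxy}triisopropylsilane | COc1cc(OC(C)(C)C#C)ccc1[C@H](C)OCC(=C)c1ccc(C)cc1O[Si](C(C)C)(C(C)C)C(C)C | intermediate
17 | {2-[2-({(1S)-1-[2-methoxy-4-(2-methylbut-3-yn-2-yloxy)phenyl]ethoxy}methyl)oxiran-2-yl]-5-methylphenoxy}triisopropylsilane (both epimers at the oxirane carbon) | COc1cc(OC(C)(C)C#C)ccc1[C@H](C)OCC1(CO1)c1ccc(C)cc1O[Si](C(C)C)(C(C)C)C(C)C | intermediate
18 | diethylaluminium (Z)-3-{(1S)-1-[2-methoxy-4-(2-methylbut-3-yn-2-yloxy)phenyl]ethoxy}-2-[4-methyl-2-(triisopropylsilyloxy)phenyl]prop-2-en-1-olate (formed in the flask) | COc1cc(OC(C)(C)C#C)ccc1[C@H](C)O/C=C(\CO[Al](CC)CC)c1ccc(C)cc1O[Si](C(C)C)(C(C)C)C(C)C | intermediate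
19 | (Z)-3-{(1S)-1-[2-methoxy-4-(2-methylbut-3-yn-2-yloxy)phenyl]ethoxy}-2-[4-methyl-2-(triisopropylsilyloxy)phenyl]prop-2-en-1-ol | COc1cc(OC(C)(C)C#C)ccc1[C@H](C)O/C=C(\CO)c1ccc(C)cc1O[Si](C(C)C)(C(C)C)C(C)C | intermediate
20 | tert-butyl{[(Z)-3-{(1S)-1-[2-methoxy-4-(2-methylbut-3-yn-2-yloxy)phenyl]ethoxy}-2-[4-methyl-2-(triisopropylsilyloxy)phenyl]prop-2-en-1-yl]oxy}dimethylsilane (key-step precursor) | COc1cc(OC(C)(C)C#C)ccc1[C@H](C)O/C=C(\CO[Si](C)(C)C(C)(C)C)c1ccc(C)cc1O[Si](C(C)C)(C(C)C)C(C)C | intermediate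
21 | tert-butyl{[(Z)-3-[(1S)-1-(7-methoxy-2,2-dimethyl-2H-chromen-6-yl)ethoxy]-2-[4-methyl-2-(triisopropylsilyloxy)phenyl]prop-2-en-1-yl]oxy}dimethylsilane (key-step product) | COc1cc2c(cc1[C@H](C)O/C=C(\CO[Si](C)(C)C(C)(C)C)c1ccc(C)cc1O[Si](C(C)C)(C(C)C)C(C)C)C=CC(C)(C)O2 | intermediate
22 | 2-{(Z)-3-hydroxy-1-[(1S)-1-(7-methoxy-2,2-dimethyl-2H-chromen-6-yl)ethoxy]prop-1-en-2-yl}-5-methylphenol | COc1cc2c(cc1[C@H](C)O/C=C(\CO)c1ccc(C)cc1O)C=CC(C)(C)O2 | target

**Step count**
Total steps: 12. Longest linear sequence: 9 steps (steps 1, 2, 3, 7, 8, 9, 10, 11, 12 from compound 1; equally steps 4 to 12 from compound 7).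

**Steps most likely to fail**

Risk 1, step 11. The Lewis-acidic gold centre or a trace of HNTf2 may ionise the benzylic C–O bond or add across the enol ether, and ring closure may occur in part at the carbon flanked by the two oxygens. The fallback closes ring B before any acid-labile ether exists. It sets out from ketone 4, which under the same gold catalysis (warmed in 1,2-dichloroethane if needed) should give 1-(7-methoxy-2,2-dimethyl-2H-chromen-6-yl)ethanone F1, where a regioisomer can be removed easily. The Corey–Bakshi–Shibata reduction of step 3 then gives (S)-1-(7-methoxy-2,2-dimethyl-2H-chromen-6-yl)ethanol F2. Because the chromene alkene would not survive an epoxidation, the oxirane is installed on the other fragment first: allylic alcohol 13 is epoxidised (mCPBA, NaHCO3) to {2-[4-methyl-2-(triisopropylsilyloxy)phenyl]oxiran-2-yl}methanol F3 and mesylated (MsCl, Et3N) to its methanesulfonate F4. The sodium alkoxide of F2 (NaH, DMF) is alkylated by F4 to the oxiranyl ether F5; attack at either CH2 gives the same constitution. The aluminium amide of step 9 then gives the (Z)-enol ether alcohol F6, and Bu4NF removes the aryl silyl group to rejoin the route at 22.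

Risk 2, step 9. The syn-elimination may give poor geometric selectivity about the new enol ether, or the aluminium reagent may open the tertiary benzylic oxirane to a cation that rearranges to an aldehyde. The fallback fixes the geometry by stereoretentive C–O coupling and sets out from 6 and from the oxamagnesacycle 12 of step 5. Quenching 12 with iodine in place of water should give (Z)-3-iodo-2-[4-methyl-2-(triisopropylsilyloxy)phenyl]prop-2-en-1-ol F7, with iodine cis to CH2OH as fixed by the chelate, and TBSCl/imidazole gives its silyl ether F8. Alcohol 6 is capped at the alkyne carbon (EtMgBr, 2.1 equiv, then TMSCl; any O-silyl ether is hydrolysed on aqueous work-up) to give (S)-1-{2-methoxy-4-[2-methyl-4-(trimethylsilyl)but-3-yn-2-yloxy]phenyl}ethanol F9, so that no terminal alkyne meets copper. An Ullmann-type alkenyl iodide–alcohol coupling (CuI, 3,4,7,8-tetramethyl-1,10-phenanthroline, Cs2CO3, toluene, 80 °C) joins F9 and F8 with retention of alkene geometry to the C-silylated enol ether F10. K2CO3 in MeOH removes the alkynyl silyl group to rejoin the route at 20.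

Risk 3, step 5. The ortho-silyloxy aryl Grignard reagent may form sluggishly, undergo O-to-C silyl migration, or add poorly to the propargylic alkoxide. The fallback replaces the carbometalation by cross-coupling and sets out from bromide 8. Miyaura borylation (B2pin2, Pd(dppf)Cl2, KOAc, dioxane, 90 °C) gives triisopropyl[5-methyl-2-(4,4,5,5-tetramethyl-1,3,2-dioxaborolan-2-yl)phenoxy]silane F11. Suzuki–Miyaura coupling of F11 with commercial 2-bromoprop-2-en-1-ol (Pd(PPh3)4, K3PO4, dioxane–H2O, 70 °C) rejoins the route at 13.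

**Further compounds**
F1 | step 11 | 1-(7-methoxy-2,2-dimethyl-2H-chromen-6-yl)ethanone | CC(=O)c1cc2C=CC(C)(C)Oc2cc1OC
F2 | step 11 | (S)-1-(7-methoxy-2,2-dimethyl-2H-chromen-6-yl)ethanol | COc1cc2OC(C)(C)C=Cc2cc1[C@H](C)O
F3 | step 11 | {2-[4-methyl-2-(triisopropylsilyloxy)phenyl]oxiran-2-yl}methanol (racemic) | OCC1(CO1)c1ccc(C)cc1O[Si](C(C)C)(C(C)C)C(C)C
F4 | step 11 | {2-[4-methyl-2-(triisopropylsilyloxy)phenyl]oxiran-2-yl}methyl methanesulfonate (racemic) | CS(=O)(=O)OCC1(CO1)c1ccc(C)cc1O[Si](C(C)C)(C(C)C)C(C)C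
F5 | step 11 | {2-[2-({(1S)-1-(7-methoxy-2,2-dimethyl-2H-chromen-6-yl)ethoxy}methyl)oxiran-2-yl]-5-methylphenoxy}triisopropylsilane (both epimers at the oxirane carbon) | COc1cc2OC(C)(C)C=Cc2cc1[C@H](C)OCC1(CO1)c1ccc(C)cc1O[Si](C(C)C)(C(C)C)C(C)C
F6 | step 11 | (Z)-3-[(1S)-1-(7-methoxy-2,2-dimethyl-2H-chromen-6-yl)ethoxy]-2-[4-methyl-2-(triisopropylsilyloxy)phenyl]prop-2-en-1-ol | COc1cc2OC(C)(C)C=Cc2cc1[C@H](C)O/C=C(\CO)c1ccc(C)cc1O[Si](C(C)C)(C(C)C)C(C)C
F7 | step 9 | (Z)-3-iodo-2-[4-methyl-2-(triisopropylsilyloxy)phenyl]prop-2-en-1-ol | I/C=C(\CO)c1ccc(C)cc1O[Si](C(C)C)(C(C)C)C(C)C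
F8 | step 9 | tert-butyl{[(Z)-3-iodo-2-[4-methyl-2-(triisopropylsilyloxy)phenyl]prop-2-en-1-yl]oxy}dimethylsilane | I/C=C(\CO[Si](C)(C)C(C)(C)C)c1ccc(C)cc1O[Si](C(C)C)(C(C)C)C(C)C
F9 | step 9 | (S)-1-{2-methoxy-4-[2-methyl-4-(trimethylsilyl)but-3-yn-2-yloxy]phenyl}ethanol | COc1cc(OC(C)(C)C#C[Si](C)(C)C)ccc1[C@H](C)O
F10 | step 9 | tert-butyl{[(Z)-3-{(1S)-1-[2-methoxy-4-(2-methyl-4-(trimethylsilyl)but-3-yn-2-yloxy)phenyl]ethoxy}-2-[4-methyl-2-(triisopropylsilyloxy)phenyl]prop-2-en-1-yl]oxy}dimethylsilane | COc1cc(OC(C)(C)C#C[Si](C)(C)C)ccc1[C@H](C)O/C=C(\CO[Si](C)(C)C(C)(C)C)c1ccc(C)cc1O[Si](C(C)C)(C(C)C)C(C)C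
F11 | step 5 | triisopropyl[5-methyl-2-(4,4,5,5-tetramethyl-1,3,2-dioxaborolan-2-yl)phenoxy]silane | Cc1ccc(B2OC(C)(C)C(C)(C)O2)c(O[Si](C(C)C)(C(C)C)C(C)C)c1
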